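**Plan**

- Numbering: flavanone O1, C2, C3, C4 (ketone), ring A = C4a–C8a (OH on C5, OMe on C7), ring B = C1'–C6' on C2; the apigenin unit is joined through its C8'' to C3'.
- Enabling feature: ring C is an oxygen heterocycle fused to the phenolic ring A. Its O1–C8a–C4a–C4 segment is a latent ortho-quinone methide of ring A, and its C2–C3 segment, with ring B on C2, is a 4-oxygenated styrene.
- Cuts: with C4 lowered to the methyl ether level, O1–C2 and C3–C4 are cut together ([4+2]); then the vinyl C=C (Wittig) and the biaryl bond C3'–C8'' (Suzuki–Miyaura).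
- Forward: the ring A salicylaldehyde comes from trihydroxybenzaldehyde by two O-alkylations; apigenin is benzylated, iodinated at C8'' and coupled with the ring B boronate; methylenation gives the styrene. Ring C, the only ring built, is closed by the cycloaddition, then C4–OMe is taken to C4–OH and C4=O, and the benzyl ethers are removed.
- Stereochemistry: C2 (S) is the only stereocentre of the target and is set in the cycloaddition by a chiral Brønsted acid. The C4 centre formed alongside is erased by oxidation.

Key step: step 9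

Assumption: the C3'–C8'' biaryl axis is taken to rotate freely at room temperature (the target is drawn without axial configuration), so C2 is the only stereogenic element to control.

Assumption: the sense of induction of the chiral acid in step 9 cannot be predicted for this new reaction; a first run settles which enantiomer of the catalyst favours the (2S)-product.

**Route**

Step 1
Reactants: 1 2,4,6-trihydroxybenzaldehyde
Product: 2 2,6-dihydroxy-4-methoxybenzaldehyde
Conditions: Me2SO4 (1.0 equiv), K2CO3 (1.0 equiv), acetone, 0 °C to rt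
Reagents that add atoms: dimethyl sulfate, COS(=O)(=O)OC
Why: Williamson O-methylation in which the 4-OH, the most acidic hydroxyl and the only one not hydrogen-bonded to the aldehyde, should react first when base and alkylating agent are limited to one equivalent.

Step 2
Reactants: 2 2,6-dihydroxy-4-methoxybenzaldehyde
Product: 3 2-benzyloxy-6-hydroxy-4-methoxybenzaldehyde
Conditions: BnBr (1.05 equiv), K2CO3 (1.1 equiv), DMF, rt
Reagents that add atoms: benzyl bromide, BrCc1ccccc1
Why: Williamson etherification of one of two equivalent phenols, which should stop at the monoether because the remaining hydroxyl is then locked in the hydrogen bond to the aldehyde and is far less nucleophilic.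

Step 3
Reactants: 4 apigenin
Product: 5 5,7,4'-tri-O-benzylapigenin
Conditions: BnBr (4.5 equiv), K2CO3 (6 equiv), DMF, 80 °C
Reagents that add atoms: benzyl bromide, BrCc1ccccc1
Why: exhaustive Williamson benzylation, with excess reagent and heat so that the chelated 5-OH is also alkylated, as is routine for 5-hydroxyflavones.

Step 4
Reactants: 5 5,7,4'-tri-O-benzylapigenin
Product: 6 8-iodo-5,7,4'-tri-O-benzylapigenin
Conditions: NIS (1.1 equiv), CF3CO2H (0.3 equiv), CH2Cl2/MeCN, 0 °C to rt, dark
Reagents that add atoms: N-iodosuccinimide, O=C1CCC(=O)N1I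
Why: electrophilic aromatic iodination, which on 5,7-dialkoxyflavones with the 5-oxygen capped goes to C8 (ortho to the ring oxygen and the 7-alkoxy group, para to the 5-alkoxy group) and not to C6, which is flanked by two benzyloxy groups, or to the less activated ring of the 4-benzyloxyphenyl group.

Step 5
Reactants: 7 3-bromo-4-hydroxybenzaldehyde
Product: 8 4-benzyloxy-3-bromobenzaldehyde
Conditions: BnBr (1.1 equiv), K2CO3 (1.5 equiv), DMF, rt
Reagents that add atoms: benzyl bromide, BrCc1ccccc1
Why: Williamson etherification of an acidic para-formyl phenol, a routine protection.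

Step 6
Reactants: 8 4-benzyloxy-3-bromobenzaldehyde
Product: 9 4-benzyloxy-3-(4,4,5,5-tetramethyl-1,3,2-dioxaborolan-2-yl)benzaldehyde
Conditions: B2pin2 (1.2 equiv), PdCl2(dppf) (3 mol %), KOAc (3 equiv), 1,4-dioxane, 85 °C
Reagents that add atoms: bis(pinacolato)diboron, CC1(C)OB(OC1(C)C)B1OC(C)(C)C(C)(C)O1
Why: Miyaura borylation of an aryl bromide, which tolerates the aldehyde and the benzyl ether and, with the weak base KOAc, should not go on to homocoupling.

Step 7
Reactants: 6 8-iodo-5,7,4'-tri-O-benzylapigenin; 9 4-benzyloxy-3-(4,4,5,5-tetramethyl-1,3,2-dioxaborolan-2-yl)benzaldehyde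
Product: 10 4-benzyloxy-3-[5,7-bis(benzyloxy)-2-(4-benzyloxyphenyl)-4-oxo-4H-chromen-8-yl]benzaldehyde
Conditions: Pd(OAc)2 (5 mol %), SPhos (10 mol %), K3PO4 (3 equiv), toluene/H2O (10:1), 90 °C
Reagents that add atoms: none
Why: Suzuki–Miyaura coupling of an 8-iodoflavone with an ortho-alkoxyaryl boronate, the standard way to the 3',8''-biflavonoid axis, with a bulky biarylphosphine to help the tri-ortho-substituted biaryl form.

Step 8
Reactants: 10 4-benzyloxy-3-[5,7-bis(benzyloxy)-2-(4-benzyloxyphenyl)-4-oxo-4H-chromen-8-yl]benzaldehyde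
Product: 11 5,7-bis(benzyloxy)-2-(4-benzyloxyphenyl)-8-(2-benzyloxy-5-vinylphenyl)-4H-chromen-4-one
Conditions: Ph3PCH3Br (1.3 equiv), KOtBu (1.25 equiv), THF, 0 °C; then 10, 0 °C to rt
Reagents that add atoms: methyltriphenylphosphonium bromide, C[P+](c1ccccc1)(c1ccccc1)c1ccccc1.[Br-]
Why: Wittig methylenation, in which the aryl aldehyde should be consumed at 0 °C well before the ylide can attack the vinylogous ester carbonyl of the flavone.

Step 9
Reactants: 3 2-benzyloxy-6-hydroxy-4-methoxybenzaldehyde; 11 5,7-bis(benzyloxy)-2-(4-benzyloxyphenyl)-8-(2-benzyloxy-5-vinylphenyl)-4H-chromen-4-one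
Product: 14 (2S,4S)-5-benzyloxy-2-{4-benzyloxy-3-[5,7-bis(benzyloxy)-2-(4-benzyloxyphenyl)-4-oxo-4H-chromen-8-yl]phenyl}-4,7-dimethoxychromane, via dimethyl acetal 12 (not isolated), via methoxy ortho-quinone methide 13 (not isolated)
Conditions: 3 (1.5 equiv), HC(OMe)3 (2 equiv), 3,3'-bis(2,4,6-triisopropylphenyl)-BINOL N-triflylphosphoramide (10 mol %, enantiomer chosen for 2S), toluene, rt, 1 h; then −40 °C, slow addition of 11; Et3N quench at −40 °C
Reagents that add atoms: trimethyl orthoformate, COC(OC)OC
Why: Proposed new method: the acid first turns 3 and trimethyl orthoformate into acetal 12 and then ionises it to the methoxy-substituted ortho-quinone methide 13 (equally an aryl oxocarbenium ion carrying the free phenol), which stays hydrogen-bonded to the chiral phosphoramide anion; the CH2 terminus of styrene 11 attacks the methide carbon (C3–C4), the C2 benzylic cation, stabilised by the para-benzyloxy group, is captured by the ring A oxygen (O1–C2), and rearomatisation of ring A drives the process. The closest known reaction types are the achiral acid-catalysed three-component [4+2] reaction of salicylaldehydes, orthoformates and styrenes to 2,4-cis-4-alkoxyflavans and the chiral phosphoric acid-catalysed cycloadditions of ortho-quinone methides generated from ortho-hydroxybenzyl alcohols; an intermolecular enantioselective version with an alkoxy-substituted quinone methide has not been shown. Ring C closes as the six-membered ring of an intermolecular inverse-electron-demand oxa-[4+2] cycloaddition, four atoms (O1, C8a, C4a, C4) coming from 13 and two (C3, C2) from 11, in an asynchronous mode with C–C bond formation ahead of O–C closure. C2 (S) is to be controlled by the chiral anion, which blocks one face of the bound quinone methide and so decides which enantioface of the styrene is engaged, while C4 follows from endo approach of the aryl group (2,4-cis, hence 4S) and needs no control because it is oxidised later. The step needs regioselectivity (aryl on C2, not C3), which the polarisation of the styrene by its 4-benzyloxy group secures, and enantiofacial selectivity at C2, which rests on the catalyst alone and on ring closure outrunning rotation of the C2 cation and re-ionisation of the product, hence the low temperature, the slow addition of 11 and the amine quench.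

Step 10
Reactants: 14 (2S,4S)-5-benzyloxy-2-{4-benzyloxy-3-[5,7-bis(benzyloxy)-2-(4-benzyloxyphenyl)-4-oxo-4H-chromen-8-yl]phenyl}-4,7-dimethoxychromane
Product: 15 (2S)-5-benzyloxy-2-{4-benzyloxy-3-[5,7-bis(benzyloxy)-2-(4-benzyloxyphenyl)-4-oxo-4H-chromen-8-yl]phenyl}-7-methoxychroman-4-ol (mixture of C4 epimers)
Conditions: p-TsOH·H2O (10 mol %), THF/H2O (3:1), 0.02 M, rt; aq NaHCO3 quench
Reagents that add atoms: water, O
Why: SN1 solvolysis of a benzylic methyl ether whose C4 cation is stabilised by the three oxygen substituents of ring A, so that dilute acid and a large excess of water should exchange OMe for OH without ionising the much less activated O1–C2 bond; the C4 epimer mixture is of no consequence.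

Step 11
Reactants: 15 (2S)-5-benzyloxy-2-{4-benzyloxy-3-[5,7-bis(benzyloxy)-2-(4-benzyloxyphenyl)-4-oxo-4H-chromen-8-yl]phenyl}-7-methoxychroman-4-ol
Product: 16 (2S)-5-benzyloxy-2-{4-benzyloxy-3-[5,7-bis(benzyloxy)-2-(4-benzyloxyphenyl)-4-oxo-4H-chromen-8-yl]phenyl}-7-methoxychroman-4-one
Conditions: nPr4N[RuO4] (5 mol %), NMO (1.5 equiv), 4 Å MS, CH2Cl2, rt (15 used crude)
Reagents that add atoms: none
Why: Ley–Griffith oxidation of a secondary benzylic alcohol under essentially neutral conditions, which should neither ionise C4 nor open ring C by retro-oxa-Michael reaction, so the C2 configuration is kept while the C4 centre disappears.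

Step 12
Reactants: 16 (2S)-5-benzyloxy-2-{4-benzyloxy-3-[5,7-bis(benzyloxy)-2-(4-benzyloxyphenyl)-4-oxo-4H-chromen-8-yl]phenyl}-7-methoxychroman-4-one
Product: 17 (2S)-5-hydroxy-2-{4-hydroxy-3-[5,7-dihydroxy-2-(4-hydroxyphenyl)-4-oxo-4H-chromen-8-yl]phenyl}-7-methoxychroman-4-one (CNP0107492.1)
Conditions: H2 (1 atm), 10% Pd/C, THF/MeOH (1:1), rt, stopped when uptake ceases
Reagents that add atoms: none
Why: hydrogenolysis of five aryl benzyl ethers under neutral conditions, as used routinely on benzylated flavones and flavanones, which should leave the methyl ether, the flavone double bond, the aryl ketone and the base- and acid-sensitive C2 centre untouched.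

**Compound list**

1 | 2,4,6-trihydroxybenzaldehyde | O=Cc1c(O)cc(O)cc1O | starting material
2 | 2,6-dihydroxy-4-methoxybenzaldehyde | COc1cc(O)c(C=O)c(O)c1 | intermediate
3 | 2-benzyloxy-6-hydroxy-4-methoxybenzaldehyde | COc1cc(O)c(C=O)c(OCc2ccccc2)c1 | intermediate
4 | apigenin | O=c1cc(-c2ccc(O)cc2)oc2cc(O)cc(O)c12 | starting material
5 | 5,7,4'-tri-O-benzylapigenin | O=c1cc(-c2ccc(OCc3ccccc3)cc2)oc2cc(OCc3ccccc3)cc(OCc3ccccc3)c12 | intermediate
6 | 8-iodo-5,7,4'-tri-O-benzylapigenin | O=c1cc(-c2ccc(OCc3ccccc3)cc2)oc2c(I)c(OCc3ccccc3)cc(OCc3ccccc3)c12 | intermediate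
7 | 3-bromo-4-hydroxybenzaldehyde | O=Cc1ccc(O)c(Br)c1 | starting material
8 | 4-benzyloxy-3-bromobenzaldehyde | O=Cc1ccc(OCc2ccccc2)c(Br)c1 | intermediate
9 | 4-benzyloxy-3-(4,4,5,5-tetramethyl-1,3,2-dioxaborolan-2-yl)benzaldehyde | O=Cc1ccc(OCc2ccccc2)c(B2OC(C)(C)C(C)(C)O2)c1 | intermediate
10 | 4-benzyloxy-3-[5,7-bis(benzyloxy)-2-(4-benzyloxyphenyl)-4-oxo-4H-chromen-8-yl]benzaldehyde | O=Cc1ccc(OCc2ccccc2)c(-c2c(OCc3ccccc3)cc(OCc3ccccc3)c3c(=O)cc(-c4ccc(OCc5ccccc5)cc4)oc23)c1 | intermediate
11 | 5,7-bis(benzyloxy)-2-(4-benzyloxyphenyl)-8-(2-benzyloxy-5-vinylphenyl)-4H-chromen-4-one | C=Cc1ccc(OCc2ccccc2)c(-c2c(OCc3ccccc3)cc(OCc3ccccc3)c3c(=O)cc(-c4ccc(OCc5ccccc5)cc4)oc23)c1 | intermediate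
12 | 3-benzyloxy-2-(dimethoxymethyl)-5-methoxyphenol (dimethyl acetal of 3, not isolated) | COc1cc(O)c(C(OC)OC)c(OCc2ccccc2)c1 | intermediate
13 | 5-benzyloxy-3-methoxy-6-(methoxymethylidene)cyclohexa-2,4-dien-1-one (methoxy ortho-quinone methide, not isolated, geometry of the exocyclic double bond not assigned) | COC=C1C(=O)C=C(OC)C=C1OCc1ccccc1 | intermediate
14 | (2S,4S)-5-benzyloxy-2-{4-benzyloxy-3-[5,7-bis(benzyloxy)-2-(4-benzyloxyphenyl)-4-oxo-4H-chromen-8-yl]phenyl}-4,7-dimethoxychromane (2,4-cis) | COc1cc(OCc2ccccc2)c2c(c1)O[C@H](c1ccc(OCc3ccccc3)c(-c3c(OCc4ccccc4)cc(OCc4ccccc4)c4c(=O)cc(-c5ccc(OCc6ccccc6)cc5)oc34)c1)C[C@@H]2OC | intermediate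
15 | (2S)-5-benzyloxy-2-{4-benzyloxy-3-[5,7-bis(benzyloxy)-2-(4-benzyloxyphenyl)-4-oxo-4H-chromen-8-yl]phenyl}-7-methoxychroman-4-ol (C4 epimer mixture, C4 drawn without configuration) | COc1cc(OCc2ccccc2)c2c(c1)O[C@H](c1ccc(OCc3ccccc3)c(-c3c(OCc4ccccc4)cc(OCc4ccccc4)c4c(=O)cc(-c5ccc(OCc6ccccc6)cc5)oc34)c1)CC2O | intermediate
16 | (2S)-5-benzyloxy-2-{4-benzyloxy-3-[5,7-bis(benzyloxy)-2-(4-benzyloxyphenyl)-4-oxo-4H-chromen-8-yl]phenyl}-7-methoxychroman-4-one | COc1cc(OCc2ccccc2)c2c(c1)O[C@H](c1ccc(OCc3ccccc3)c(-c3c(OCc4ccccc4)cc(OCc4ccccc4)c4c(=O)cc(-c5ccc(OCc6ccccc6)cc5)oc34)c1)CC2=O | intermediate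
17 | (2S)-5-hydroxy-2-{4-hydroxy-3-[5,7-dihydroxy-2-(4-hydroxyphenyl)-4-oxo-4H-chromen-8-yl]phenyl}-7-methoxychroman-4-one (CNP0107492.1) | COc1cc(O)c2c(c1)O[C@H](c1ccc(O)c(-c3c(O)cc(O)c4c(=O)cc(-c5ccc(O)cc5)oc34)c1)CC2=O | target

**Summary**

Total step count: 12. Longest linear sequence: 8 steps (steps 3, 4, 7, 8, 9, 10, 11, 12 from apigenin; equally steps 5, 6, 7, 8, 9, 10, 11, 12 from the bromo aldehyde).

**Steps most likely to fail**

Step 9 (proposed new method). The ion pair may not discriminate the two faces at C2, or the C2 cation may rotate before ring closure, giving low enantiomeric purity. The electron-rich styrene may also oligomerise under acid, and the flavone carbonyl may tie up the catalyst. The fallback sets out from 3 and 11 and uses known chemistry: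
- The cycloaddition is run with trimethyl orthoformate and the achiral Lewis acid Sc(OTf)3 (10 mol %) in CH2Cl2 at rt, the established racemic three-component reaction, to give the racemic 2,4-cis-4-methoxyflavan F1.
- Solvolysis as in step 10 gives the racemic flavan-4-ol F2, and oxidation as in step 11 gives the racemic flavanone F3.
- F3 is resolved kinetically by asymmetric transfer hydrogenation with RuCl(p-cymene)[(R,R)-TsDPEN] and HCO2H/Et3N in EtOAc at rt. By analogy with simple aryl ketones this should reduce the (2R)-ketone to the (2R,4R)-flavan-4-ol F4 and leave the (2S)-ketone.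
- After chromatographic separation the route is rejoined at 16, with at most half of the material.

Step 10. The C4 cation may lose a C3 proton to give the flav-3-ene or be trapped by an electron-rich arene (oligomerisation) instead of by water. Prolonged acid exposure could also ionise O1–C2 and erode the C2 configuration. The fallback sets out from 14 and oxidises the benzylic methyl ether directly with DDQ (1.2 equiv) in CH2Cl2/pH 7 buffer at 0 °C. Hydride abstraction from C4 gives a methoxy-stabilised oxocarbenium ion, which water converts into the ketone and methanol. The route is rejoined at 16, bypassing 15, and no compound outside the list is made (F0).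

Step 12. Hydrogenation may run on to saturate the flavone C2''–C3'' double bond or cleave the benzylic O1–C2 bond, or it may stall at partly benzylated stages through poor solubility. The fallback sets out from 16 and removes the benzyl groups by Lewis acid cleavage with BCl3 (excess) and pentamethylbenzene as cation scavenger in CH2Cl2 at −78 °C, with a methanol quench at low temperature. The aryl methyl ether is expected to survive at this temperature. The route is rejoined at 17, and no compound outside the list is made (F0).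

Further compounds
F1 | step 9 | racemic 2,4-cis-5-benzyloxy-2-{4-benzyloxy-3-[5,7-bis(benzyloxy)-2-(4-benzyloxyphenyl)-4-oxo-4H-chromen-8-yl]phenyl}-4,7-dimethoxychromane (racemate of 14, drawn without configuration) | COc1cc(OCc2ccccc2)c2c(c1)OC(c1ccc(OCc3ccccc3)c(-c3c(OCc4ccccc4)cc(OCc4ccccc4)c4c(=O)cc(-c5ccc(OCc6ccccc6)cc5)oc34)c1)CC2OC
F2 | step 9 | racemic 5-benzyloxy-2-{4-benzyloxy-3-[5,7-bis(benzyloxy)-2-(4-benzyloxyphenyl)-4-oxo-4H-chromen-8-yl]phenyl}-7-methoxychroman-4-ol (C4 epimer mixture, drawn without configuration) | COc1cc(OCc2ccccc2)c2c(c1)OC(c1ccc(OCc3ccccc3)c(-c3c(OCc4ccccc4)cc(OCc4ccccc4)c4c(=O)cc(-c5ccc(OCc6ccccc6)cc5)oc34)c1)CC2O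
F3 | step 9 | racemic 5-benzyloxy-2-{4-benzyloxy-3-[5,7-bis(benzyloxy)-2-(4-benzyloxyphenyl)-4-oxo-4H-chromen-8-yl]phenyl}-7-methoxychroman-4-one (racemate of 16, drawn without configuration) | COc1cc(OCc2ccccc2)c2c(c1)OC(c1ccc(OCc3ccccc3)c(-c3c(OCc4ccccc4)cc(OCc4ccccc4)c4c(=O)cc(-c5ccc(OCc6ccccc6)cc5)oc34)c1)CC2=O
F4 | step 9 | (2R,4R)-5-benzyloxy-2-{4-benzyloxy-3-[5,7-bis(benzyloxy)-2-(4-benzyloxyphenyl)-4-oxo-4H-chromen-8-yl]phenyl}-7-methoxychroman-4-ol (2,4-cis) | COc1cc(OCc2ccccc2)c2c(c1)O[C@@H](c1ccc(OCc3ccccc3)c(-c3c(OCc4ccccc4)cc(OCc4ccccc4)c4c(=O)cc(-c5ccc(OCc6ccccc6)cc5)oc34)c1)C[C@H]2O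
F0 | step 10 | none | none
F0 | step 12 | none | none
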